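(The earlier runs and the new flask are simulated with made-up constants; scatter was added.)

The decade was the unit I reckoned in while choosing what to change in the next run: the leverage of a setting, its log–log slope, is the decades of reacted fraction of the electrophile charge gained per decade of that setting.

the same everywhere: electrophile 20 mM; nucleophile 1.05 equiv

|  | free base | remark | time |
|---|---|---|---|
| Saturday's | 0.96 equiv | run made earlier |  |
| Tuesday's | 1.6 equiv | run made earlier |  |
| west | 1.80 equiv |  | 6.0 h |
| south | 1.20 equiv |  | 6.0 h |

| run | time / h | electrophile / % | target / % |
|---|---|---|---|
| Saturday's | 0.500 | 94.4 | 5.4 |
| Saturday's | 0.833 | 91.8 | 8.7 |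
| Saturday's | 1.50 | 86.8 | 13.5 |
| Saturday's | 3.00 | 77.3 | 23.3 |
| Saturday's | 6.00 | 65.0 | 34.9 |
| Tuesday's | 0.500 | 94.7 | 5.4 |
| Tuesday's | 1.50 | 86.2 | 13.5 |
| Tuesday's | 3.00 | 76.7 | 23.2 |
| Tuesday's | 4.00 | 72.1 | 27.9 |
| Tuesday's | 6.00 | 64.6 | 34.8 |

(readings scatter by 0.3 percentage points)

* part of the electrophile that has reacted at the end, west
* part of the electrophile that has reacted at the end, south
* what raising the equivalents of free base from its lowest to its highest value here does to the part of the electrophile that has reacted (changes below 5 percentage points count as none) (it rises / no change / it falls)

Saturday's and Tuesday's runs differed in free base, 0.96 equiv against 1.6 equiv, and at 6.00 h they had reacted fractions of 35.0 % and 35.4 %, a gap of 0.4 percentage points beside a reading scatter of 0.3 points. That gave free base a leverage of 0.0222, a reading I could not tell from zero. Pooling the two runs, the reacted fraction grew from 23.0 % at 3.00 h to 35.2 % at 6.00 h, so I read, over that span of the runs, a leverage of time of 0.614, decades of reacted fraction per decade of hours. Scaling Tuesday's run up to west and Saturday's run up to south, I reckoned 35.5 % for west and 35.2 % for south, a difference of 0.30 points against the 5 points that counts as a change. My decision for the next run was therefore to expect the same from the free base charges of west and south and to keep the clock exact, since time had more leverage than free base.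

The forecast gave 35.2 % for west, 35.2 % for south and no change, on this ground: “The rate is therefore effectively zero order in free base across this range.” My west stood 0.30 points above its figure.

West gave 35.2 % and south 35.0 %, and the trend was no change, with 0.24 points between the lowest and highest free base. At 6.00 h protonated nucleophile in west stood at 26.4 % of the electrophile charged, more than salt of the base at 4.19 %, and the path to that salt made no difference to west. Taken back to 4.53 h, the nearest earlier time at which south's answer had moved by 5 points, the leverage of time reckoned a fall of 5.5 points for south.

    nucleophile + acid set free ⇌ protonated nucleophile, settled at all times (K = 1100 /M)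
    acid set free + free base ⇌ salt of the base (K = 61.0 /M, k = 0.550 /M/min)
    acid set free + free base ⇌ idle adduct, settled at all times (K = 19.0 /M)
    electrophile + nucleophile → acid set free + target (k = 0.0910 /M/min)

For west read at 4.0 h, the leverage of time gave 27.4 % reacted; the computed result was 27.9 %.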